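0.645 mM is where free monomer stands at 5.00 min in the noon run, and dawn and midnight read 12.8 % and 12.9 % at that time, against 12.9 % in noon. I read this level as the equilibrium monomer concentration, where growth and loss at the chain ends balance. I treat that balance as reached quickly and ask what monomer remains to share out.

| setting | noon | dawn | midnight | teal | amber |
|---|---|---|---|---|---|
| free monomer | 5 mM | 5 mM | 5 mM | 5.0 mM | 5.0 mM |
| protic impurity | 0.93 mM | 1.5 mM | 1.9 mM | 2.50 mM | 0.800 mM |
| initiator | 10 µM | 10 µM | 10 µM | 10 µM | 10 µM |
| remark | run made earlier | run made earlier | run made earlier |  |  |
| time |  |  |  | 10 min | 10 min |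

| run | time / min | monomer in chains / % | free monomer / % |
|---|---|---|---|
| noon | 0.417 | 26.3 | 59.2 |
| noon | 0.833 | 43.8 | 36.6 |
| noon | 1.33 | 53.9 | 24.2 |
| noon | 2.50 | 58.7 | 14.3 |
| noon | 5.00 | 57.9 | 12.9 |
| dawn | 0.417 | 24.6 | 54.6 |
| dawn | 1.33 | 47.0 | 21.8 |
| dawn | 2.50 | 50.9 | 13.7 |
| dawn | 4.00 | 48.7 | 13.1 |
| dawn | 5.00 | 47.2 | 12.8 |
| midnight | 0.417 | 23.8 | 52.1 |
| midnight | 1.33 | 43.2 | 19.4 |
| midnight | 2.50 | 44.8 | 13.3 |
| midnight | 4.00 | 41.8 | 12.5 |
| midnight | 5.00 | 39.9 | 12.9 |

(readings scatter by 0.3 percentage points)

- the average divides the monomer in chains by the number of chains begun, living and dead together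
- the earlier runs do not show the number of chains; that part of a forecast is a guess

- which of the two ends with the longer chains by the average number of monomer units in a chain (chains begun, living or dead) ("neither" if they lie within 10 %) (teal / amber / neither)
- average number of monomer units in a chain (chains begun, living or dead) at the end, teal
- average number of monomer units in a chain (chains begun, living or dead) at the end, amber

I build the flask one process at a time. With the main step by itself, chains hold the charge minus that level, 4.36 mM in teal and amber alike. At one chain per initiator, that is a length of 436. This chain count is a guess that the runs do not test.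

Next comes the protic impurity. At 5.00 min, the monomer missing from both columns, less the impurity charged, is 0.530 mM in noon and 0.460 mM in midnight. So I count one monomer lost per impurity. That takes teal to 186 and amber to 356.

Last comes a slow drain. The noon sum of both columns falls at 0.0440 mM min⁻¹ between 2.50 min and 5.00 min. Adding that rate from 5.00 min to 10 min onto the noon remainder, I estimate the drain at 0.750 mM.

Teal keeps 1.10 mM and amber 2.80 mM of the chain budget, which is [free monomer] charged minus [protic impurity] charged, minus the level and the drain. Divided by [initiator] charged, the budget gives 110 for teal and 280 for amber, so I expect longer chains in amber than in teal.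

The forecast says amber, with 105 for teal (range 20 to 140) and 255 for amber (range 60 to 320), both less than my figures, and it adds “This count is a guess”.

The flask gives amber, with 104 in teal and 261 in amber.

    free monomer + initiator → living end + monomer in chains (k = 38.0 L mol⁻¹ s⁻¹)
    free monomer + living end → monomer in chains + living end, rate k2*[living end]*[free monomer] (k = 2200 L mol⁻¹ s⁻¹)
    monomer in chains + living end → free monomer + living end, rate k3*[living end] as long as [monomer in chains] is above zero (k = 1.60 s⁻¹)
    protic impurity + free monomer → quenched substrate (k = 9.40 L mol⁻¹ s⁻¹)
    free monomer → uncatalysed product (k = 0.00160 s⁻¹)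

Amber ends longer because of its lower [protic impurity]: with teal's charge, its 261 becomes 104. Teal's budget of 1.10 mM stands against 1.04 mM of monomer in chains at 10.0 min. A neighbour like teal but charged with 6.2 mM of protic impurity has a budget of −2.60 mM, which is below zero. That neighbour holds 0 % monomer in chains at 10.0 min, and its average length is 2.56 × 10⁻⁵.

The readings are calculated from invented constants, noise included.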